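**Retrosynthetic overview**
1. The route rests on C4, the carbonyl carbon of pyranone ring C. It is bonded to C4a of ring A, whose five other carbons all bear oxygen, and to C3 of the C3–C2 unit that carries ring B. Cutting C4a–C4 and C4–C3 leaves carbon monoxide, iodopentamethoxybenzene (mirror plane through C–I) and a ring B arylacetylene.
2. Rings A and B enter as arenes. Ring C is the only ring formed, after the key step, by ICl-induced 6-endo-dig closure of O1–C2. Either of the two equivalent ortho methoxy groups gives the same 3-iodoflavone.
3. The C3 iodide is the handle for the C3 oxygen: I/Mg exchange, borate, peroxide, then MeI. This polarity inversion is preferred to hot methoxide, which could add to C2 of the iodoflavone and contract ring C.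
4. BCl3 finally frees 2'-OH and 4'-OH (benzyl ethers) and 5-OH (chelated methyl ether). The target has no stereocentre.
5. The iodide comes from 1,2,3-trimethoxybenzene (dibromination, double copper-catalysed methoxylation, lithiation–iodination). The alkyne comes from 2,4-dihydroxybenzaldehyde (benzylation, Ohira–Bestmann homologation).

Key step: step 6

**Step 1**
Reactants: 1 1,2,3-trimethoxybenzene
Product: 2 1,5-dibromo-2,3,4-trimethoxybenzene
Conditions: NBS (2.2 equiv), MeCN, 0 °C to rt
Reagents that add atoms: N-bromosuccinimide, O=C1CCC(=O)N1Br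
Why: Electrophilic aromatic bromination, in which C4 and C6 of 1 are each ortho to one outer methoxy group and para to the other, whereas C5 is activated only by the twisted central methoxy group, so both bromines should enter beside the C–H that remains.

**Step 2**
Reactants: 2 1,5-dibromo-2,3,4-trimethoxybenzene
Product: 3 pentamethoxybenzene
Conditions: NaOMe (25% in MeOH, 8 equiv), CuBr (0.3 equiv), DMF, 110 °C
Reagents that add atoms: sodium methoxide, [Na+].[O-]C
Why: Ullmann-type methoxylation of aryl bromides under monovalent copper catalysis, a standard way to polymethoxyarenes, helped here because each bromide has only one ortho substituent and the ring carries nothing that methoxide can harm.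

**Step 3**
Reactants: 3 pentamethoxybenzene
Product: 5 1-iodo-2,3,4,5,6-pentamethoxybenzene, via pentamethoxyphenyllithium 4 (not isolated)
Conditions: n-BuLi (1.1 equiv), THF, 0 °C; I2 (1.2 equiv), −78 °C to rt
Reagents that add atoms: iodine, II; n-butyllithium, [Li]CCCC (lithium in 4 only)
Why: Directed ortho-lithiation followed by iodinolysis, in which the only ring C–H lies between two methoxy groups that acidify it and bind lithium, and the easily oxidised ring is never exposed to an electrophilic iodinating oxidant.

**Step 4**
Reactants: 6 2,4-dihydroxybenzaldehyde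
Product: 7 2,4-bis(benzyloxy)benzaldehyde
Conditions: BnBr (2.3 equiv), K2CO3 (3 equiv), DMF, 60 °C
Reagents that add atoms: benzyl bromide, BrCc1ccccc1
Why: Williamson ether synthesis, with excess reagent and gentle heating so that the hydrogen-bonded 2-OH is alkylated as well as the 4-OH.

**Step 5**
Reactants: 7 2,4-bis(benzyloxy)benzaldehyde
Product: 8 2,4-bis(benzyloxy)-1-ethynylbenzene
Conditions: Ohira–Bestmann reagent (1.3 equiv), K2CO3 (2 equiv), MeOH–THF, rt
Reagents that add atoms: dimethyl (1-diazo-2-oxopropyl)phosphonate, CC(=O)C(=[N+]=[N-])P(=O)(OC)OC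
Why: Ohira–Bestmann variant of the Seyferth–Gilbert homologation, in which methanolysis releases the diazomethylphosphonate anion, this olefinates the aldehyde, and loss of N2 with a 1,2-hydrogen shift gives the terminal alkyne under mild base that leaves benzyl ethers untouched.

**Step 6**
Reactants: 5 1-iodo-2,3,4,5,6-pentamethoxybenzene; 8 2,4-bis(benzyloxy)-1-ethynylbenzene; 9 carbon monoxide
Product: 10 3-[2,4-bis(benzyloxy)phenyl]-1-(pentamethoxyphenyl)prop-2-yn-1-one
Conditions: PdCl2(PPh3)2 (5 mol %), CuI (2 mol %), Et3N (3 equiv), THF, CO (5 bar), 50 °C, slow addition of 8, degassed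
Reagents that add atoms: carbon monoxide 9, [C-]#[O+]
Why: PdCl2(PPh3)2 is reduced in the flask to a zerovalent palladium phosphine species that adds oxidatively to the C–I bond of 5; migration of the crowded aryl group onto bound CO gives an aroyl iodide complex of divalent palladium, the alkynylcopper species made from 8, CuI and Et3N passes its alkynyl group to palladium, and reductive elimination forms 10 with the new C4a–C4 and C4–C3 bonds. The reaction type is the carbonylative Sonogashira coupling, an established three-component route from aryl iodides, CO and terminal alkynes to aryl alkynyl ketones. No ring closes and no stereocentre arises in this step. The selectivity needed is carbonylation before alkynyl transfer: the two ortho methoxy groups shield the aryl–palladium bond from transmetalation and gain strain relief when the aryl group moves to CO, while CO pressure and slow addition of 8 keep the acyl pathway ahead of direct alkynylation. Oxygen-free handling and a low CuI loading hold back Glaser dimerisation of 8, and Et3N, being tertiary, cannot add to the ynone. Because 5 has a mirror plane through C–I and the para carbon, a single ynone results and its two ortho methoxy groups are equivalent for the later ring closure.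

**Step 7**
Reactants: 10 3-[2,4-bis(benzyloxy)phenyl]-1-(pentamethoxyphenyl)prop-2-yn-1-one
Product: 11 2-[2,4-bis(benzyloxy)phenyl]-3-iodo-5,6,7,8-tetramethoxy-4H-chromen-4-one
Conditions: ICl (1.2 equiv), CH2Cl2, −78 °C; aq Na2S2O3
Reagents that add atoms: iodine monochloride, ClI
Why: Iodine monochloride-induced 6-endo-dig iodocyclisation of a 2-methoxyaryl ynone, in which iodonium activation builds positive charge at C2 next to donor ring B, an ortho methoxy oxygen of ring A attacks there and chloride strips the methyl group from the oxonium ion, while attack by the 2'-benzyloxy oxygen would need the electron-poor carbon alpha to the carbonyl, and the low temperature with little excess ICl spares ring B from iodination.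

**Step 8**
Reactants: 11 2-[2,4-bis(benzyloxy)phenyl]-3-iodo-5,6,7,8-tetramethoxy-4H-chromen-4-one
Product: 14 2-[2,4-bis(benzyloxy)phenyl]-3-hydroxy-5,6,7,8-tetramethoxy-4H-chromen-4-one, via 3-chloromagnesioflavone 12 (not isolated), via dimethyl flavon-3-ylboronate 13 (not isolated)
Conditions: i-PrMgCl·LiCl (1.15 equiv), THF, −40 °C; B(OMe)3 (3 equiv), −40 to 0 °C; AcOH, 30% H2O2, 0 °C to rt
Reagents that add atoms: hydrogen peroxide, OO (the C3 oxygen); isopropylmagnesium chloride, CC(C)[Mg]Cl (MgCl in 12 only); trimethyl borate, COB(OC)OC (B(OMe)2 in 13 only)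
Why: Iodine–magnesium exchange, borate trapping and peroxide oxidation (the arylmetal-to-phenol sequence), which fits because C3-metalated flavones are known to be caught by trimethyl borate and oxidised to flavonols, an sp2 iodide next to a carbonyl exchanges fast at low temperature where the covalent C–Mg bond should not expel O1, and no free alkoxide ever meets the electrophilic C2.

**Step 9**
Reactants: 14 2-[2,4-bis(benzyloxy)phenyl]-3-hydroxy-5,6,7,8-tetramethoxy-4H-chromen-4-one
Product: 15 2-[2,4-bis(benzyloxy)phenyl]-3,5,6,7,8-pentamethoxy-4H-chromen-4-one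
Conditions: MeI (2 equiv), K2CO3 (2 equiv), acetone, reflux
Reagents that add atoms: iodomethane, CI
Why: Williamson O-methylation of the flavonol 3-OH, the only acidic site in 14.

**Step 10**
Reactants: 15 2-[2,4-bis(benzyloxy)phenyl]-3,5,6,7,8-pentamethoxy-4H-chromen-4-one
Product: 16 5,2',4'-trihydroxy-3,6,7,8-tetramethoxyflavone
Conditions: BCl3 (1 M in CH2Cl2, 6 equiv), C6HMe5 (6 equiv), CH2Cl2, −78 to 0 °C; aq HCl–THF
Reagents that add atoms: none
Why: Lewis acid ether cleavage, in which BCl3 with pentamethylbenzene as benzyl cation trap cleaves aryl benzyl ethers at −78 °C, and on warming boron held by C4=O closes a six-membered chelate through O5 so that chloride removes only the 5-O-methyl group, the 3-methoxy group offering only a five-membered chelate and the 6-, 7- and 8-methoxy groups none.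

**Compound list**
1 | 1,2,3-trimethoxybenzene | COc1cccc(OC)c1OC | starting material
2 | 1,5-dibromo-2,3,4-trimethoxybenzene | COc1c(Br)cc(Br)c(OC)c1OC | intermediate
3 | pentamethoxybenzene | COc1cc(OC)c(OC)c(OC)c1OC | intermediate
4 | pentamethoxyphenyllithium (not isolated) | [Li]c1c(OC)c(OC)c(OC)c(OC)c1OC | intermediate
5 | 1-iodo-2,3,4,5,6-pentamethoxybenzene | COc1c(I)c(OC)c(OC)c(OC)c1OC | intermediate
6 | 2,4-dihydroxybenzaldehyde | O=Cc1ccc(O)cc1O | starting material
7 | 2,4-bis(benzyloxy)benzaldehyde | O=Cc1ccc(OCc2ccccc2)cc1OCc1ccccc1 | intermediate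
8 | 2,4-bis(benzyloxy)-1-ethynylbenzene | C#Cc1ccc(OCc2ccccc2)cc1OCc1ccccc1 | intermediate
9 | carbon monoxide | [C-]#[O+] | starting material
10 | 3-[2,4-bis(benzyloxy)phenyl]-1-(pentamethoxyphenyl)prop-2-yn-1-one | COc1c(OC)c(OC)c(C(=O)C#Cc2ccc(OCc3ccccc3)cc2OCc2ccccc2)c(OC)c1OC | intermediate
11 | 2-[2,4-bis(benzyloxy)phenyl]-3-iodo-5,6,7,8-tetramethoxy-4H-chromen-4-one | COc1c(OC)c(OC)c2c(=O)c(I)c(-c3ccc(OCc4ccccc4)cc3OCc3ccccc3)oc2c1OC | intermediate
12 | 3-chloromagnesio derivative of the flavone, MgCl at C3 in place of iodine (not isolated) | COc1c(OC)c(OC)c2c(=O)c([Mg]Cl)c(-c3ccc(OCc4ccccc4)cc3OCc3ccccc3)oc2c1OC | intermediate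
13 | dimethyl boronate of the flavone, B(OMe)2 at C3 (not isolated) | COB(OC)c1c(-c2ccc(OCc3ccccc3)cc2OCc2ccccc2)oc2c(OC)c(OC)c(OC)c(OC)c2c1=O | intermediate
14 | 2-[2,4-bis(benzyloxy)phenyl]-3-hydroxy-5,6,7,8-tetramethoxy-4H-chromen-4-one | COc1c(OC)c(OC)c2c(=O)c(O)c(-c3ccc(OCc4ccccc4)cc3OCc3ccccc3)oc2c1OC | intermediate
15 | 2-[2,4-bis(benzyloxy)phenyl]-3,5,6,7,8-pentamethoxy-4H-chromen-4-one | COc1c(OC)c(OC)c2c(=O)c(OC)c(-c3ccc(OCc4ccccc4)cc3OCc3ccccc3)oc2c1OC | intermediate
16 | 5,2',4'-trihydroxy-3,6,7,8-tetramethoxyflavone | COc1c(OC)c(O)c2c(=O)c(OC)c(-c3ccc(O)cc3O)oc2c1OC | target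

**Step count**
Total step count: 10. Longest linear sequence: 8 (steps 1, 2, 3, 6, 7, 8, 9, 10).

**Steps most likely to fail**

Step 6. Oxidative addition of the electron-rich, doubly ortho-substituted iodide may be slow under CO. Part of the material may then leak into direct alkynylation or into oxidative dimerisation of the alkyne. The fallback builds the same two bonds by polar chemistry and sets out from 3 and 8. Lithiation of 3 to 4 as in step 3 and quenching with DMF should give 2,3,4,5,6-pentamethoxybenzaldehyde F1. Deprotonation of 8 with n-BuLi in THF at −78 °C gives the lithium acetylide F2. Its addition to the aldehyde gives the racemic propargylic alcohol 3-[2,4-bis(benzyloxy)phenyl]-1-(pentamethoxyphenyl)prop-2-yn-1-ol F3. Oxidation with MnO2 in CH2Cl2 rejoins the route at 10.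

Step 8. The C3 carbanion may expel O1 by beta-elimination and reopen ring C. The Grignard reagent may add to C4 or C2, or the boronate may be protonated before it is oxidised. The fallback introduces the oxygen by electrophilic oxidation of the C2=C3 bond and sets out from 11. Transfer hydrodeiodination with Pd(PPh3)4 and HCO2Na in DMF should give 2-[2,4-bis(benzyloxy)phenyl]-5,6,7,8-tetramethoxy-4H-chromen-4-one F4. Dimethyldioxirane in acetone–CH2Cl2 at 0 °C, a known way from polymethoxyflavones and benzyl-protected flavones to flavonols, gives the racemic 2,3-epoxide F5. A catalytic amount of TsOH opens this epoxide, and the route is rejoined at 14.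

Step 10. After the 5-O chelate has formed, demethylation may run on to the 6- or 3-methoxy group. Benzyl cations may attack the resorcinol ring B, or cleavage of the 5-O-methyl group may stay incomplete. The fallback separates the two tasks into orthogonal operations and sets out from 15. Hydrogenolysis (H2, Pd/C, EtOAc–MeOH) should give 2-(2,4-dihydroxyphenyl)-3,5,6,7,8-pentamethoxy-4H-chromen-4-one F6. Chelation-controlled mono-demethylation with anhydrous AlCl3 in MeCN then removes the 5-O-methyl group alone and arrives at 16.

**Further compounds**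
F1 | step 6 | 2,3,4,5,6-pentamethoxybenzaldehyde | COc1c(C=O)c(OC)c(OC)c(OC)c1OC
F2 | step 6 | lithium acetylide of 8 | [Li]C#Cc1ccc(OCc2ccccc2)cc1OCc1ccccc1
F3 | step 6 | racemic 3-[2,4-bis(benzyloxy)phenyl]-1-(pentamethoxyphenyl)prop-2-yn-1-ol | COc1c(OC)c(OC)c(C(O)C#Cc2ccc(OCc3ccccc3)cc2OCc2ccccc2)c(OC)c1OC
F4 | step 8 | 2-[2,4-bis(benzyloxy)phenyl]-5,6,7,8-tetramethoxy-4H-chromen-4-one | COc1c(OC)c(OC)c2c(=O)cc(-c3ccc(OCc4ccccc4)cc3OCc3ccccc3)oc2c1OC
F5 | step 8 | racemic 2,3-epoxide of F4 (oxirane cis-fused across C2–C3) | COc1c(OC)c(OC)c2c(c1OC)OC1(c3ccc(OCc4ccccc4)cc3OCc3ccccc3)OC1C2=O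
F6 | step 10 | 2-(2,4-dihydroxyphenyl)-3,5,6,7,8-pentamethoxy-4H-chromen-4-one | COc1c(OC)c(OC)c2c(=O)c(OC)c(-c3ccc(O)cc3O)oc2c1OC
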